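## Retrosynthetic overview

1. The only ring, the 31-membered lactone 9, is closed last by acyl–O bond formation from the free seco-acid 8 on a serine hydrolase (acyl-enzyme of Candida antarctica lipase B). This is the laboratory counterpart of the presumed ω-hydroxy-fatty-acyl (thio)ester → macrolactone cyclisation, with no activating group and no protecting group.
2. 8 ⇐ (15Z)-30-hydroxytriacont-15-enoic acid 7 by hydrogenation in the same pot as the ring closure.
3. 7 ⇐ Wittig union at C15=C16 of two C15 halves: carboxylate ylide 4 and aluminated 15-hydroxypentadecanal 6.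
4. Both halves ⇐ ω-pentadecalactone 1, a bulk musk chemical: O-alkyl cleavage/quaternisation gives salt 3, and DIBAL half-reduction gives 6 in situ.

Assumption: the SMILES is read as one ester carbonyl, 29 ring CH2 groups and one ring oxygen (31-membered lactone, C30H58O2); it has no stereocentre, so no enantiomer has to be controlled, and the Z/E ratio of alkene 7 is immaterial because step 3 saturates it.

## Route

Step 1
Reactants: 1 ω-pentadecalactone (oxacyclohexadecan-2-one)
Product: 3 (14-carboxytetradecyl)triphenylphosphonium bromide, via 15-bromopentadecanoic acid 2 (not isolated)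
Conditions: Ph3P·HBr (1.05 equiv), neat melt, 170 °C, 8 h, N2; triturate with Et2O
Reagents that add atoms: triphenylphosphine hydrobromide, [Br-].[PH+](c1ccccc1)(c1ccccc1)c1ccccc1
Why: Acid-mediated SN2 O-alkyl cleavage of the unstrained primary-alkyl lactone by bromide gives the ω-bromo acid, which the liberated PPh3 quaternises in the same melt (phosphonium salt formation); this is the Ph3P·HBr lactone opening used for γ-butyrolactone, applied here to a macrolactone in which any transesterified oligomer is cleaved to the same product, and no stereocentre is formed.

Step 2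
Reactants: 1 ω-pentadecalactone (oxacyclohexadecan-2-one); 3 (14-carboxytetradecyl)triphenylphosphonium bromide
Product: 7 (15Z)-30-hydroxytriacont-15-enoic acid, via ylide carboxylate 4 (not isolated), via aluminium hemiacetal 5 (not isolated), via aluminated 15-hydroxypentadecanal 6 (not isolated)
Conditions: (a) 3 (1.3 equiv), KHMDS (2.6 equiv), THF, 0 °C; (b) 1, DIBAL-H (1.05 equiv), toluene, −78 °C, 1 h; (c) cannulate (b) into (a), −78 °C → rt, 4 h; 1 M HCl
Reagents that add atoms: none
Why: One-pot DIBAL half-reduction/Wittig olefination: the tetrahedral aluminium hemiacetal is stable at −78 °C and collapses on warming to the aldehyde, which the salt-free non-stabilised ylide traps at once (carboxylate and aluminium alkoxide are spectators) to give mainly the Z-alkene under kinetic control; the geometry does not matter because the alkene is hydrogenated in step 3.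

Step 3
Reactants: 7 (15Z)-30-hydroxytriacont-15-enoic acid
Product: 9 oxacyclohentriacontan-2-one (triacontan-30-olide), via 30-hydroxytriacontanoic acid 8 (not isolated)
Conditions: H2 (1 atm), 5% Pd/C, toluene, 60 °C, 3 h; then N2 purge, dilute to 2 mM in toluene, Novozym 435 (immobilised Candida antarctica lipase B), 4 Å MS, 70 °C, 48–72 h; hot filtration, silica plug
Reagents that add atoms: none
Why: Proposed new method: Pd/C hydrogenation gives the saturated seco-acid, which the lipase takes up as a serine acyl-enzyme and releases by intramolecular attack of the ω-OH (the same acyl-enzyme → macrolactone logic as a thioesterase cyclisation), and because every linear or cyclic oligoester remains a lipase substrate, ring–chain equilibration at 2 mM (below the roughly 10 mM effective molarity of strain-free large rings) funnels material to the monomeric 31-membered lactone; the closest known chemistry is lipase-catalysed macrolactonisation of 15- and 16-hydroxy acids and lipase ring-opening polymerisation of macrolactones (its microscopic reverse), run here in one pot with a Pd catalyst as in Pd/lipase dynamic kinetic resolutions, and no stereocentre is involved.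

## Compound list

1 | ω-pentadecalactone (oxacyclohexadecan-2-one) | O=C1CCCCCCCCCCCCCCO1 | starting material
2 | 15-bromopentadecanoic acid | OC(=O)CCCCCCCCCCCCCCBr | intermediate
3 | (14-carboxytetradecyl)triphenylphosphonium bromide | OC(=O)CCCCCCCCCCCCCC[P+](c1ccccc1)(c1ccccc1)c1ccccc1.[Br-] | intermediate
4 | potassium 15-(triphenyl-λ5-phosphanylidene)pentadecanoate (ylide carboxylate) | [K+].[O-]C(=O)CCCCCCCCCCCCCC=P(c1ccccc1)(c1ccccc1)c1ccccc1 | intermediate
5 | diisobutyl(oxacyclohexadecan-2-yloxy)aluminium (aluminium hemiacetal) | CC(C)C[Al](CC(C)C)OC1CCCCCCCCCCCCCCO1 | intermediate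
6 | diisobutyl(15-oxopentadecyloxy)aluminium (aluminated 15-hydroxypentadecanal) | CC(C)C[Al](CC(C)C)OCCCCCCCCCCCCCCC=O | intermediate
7 | (15Z)-30-hydroxytriacont-15-enoic acid | OC(=O)CCCCCCCCCCCCC/C=C\CCCCCCCCCCCCCCO | intermediate
8 | 30-hydroxytriacontanoic acid | OC(=O)CCCCCCCCCCCCCCCCCCCCCCCCCCCCCO | intermediate
9 | oxacyclohentriacontan-2-one (triacontan-30-olide) | O=C1CCCCCCCCCCCCCCCCCCCCCCCCCCCCCO1 | target

## Summary

Total step count: 3.
Longest linear sequence: 3 steps (1 → 3 → 7 → 9); both C15 halves come from 1.

Steps most likely to fail, most risky first: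

Step 3. The lipase may turn over the C30 acid slowly or stall at oligoesters. The fallback sets out from 7 and returns at 9, replacing the enzyme by chemical thioester double activation and moving the hydrogenation to the end. Acid 7 is treated with 2,2'-dipyridyl disulfide and PPh3 in CH2Cl2 to give S-(pyridin-2-yl) (15Z)-30-hydroxytriacont-15-enethioate F6. This is added by syringe pump to refluxing xylene (final concentration ≤1 mM) to give (16Z)-oxacyclohentriacont-16-en-2-one F7, which is freed of sulfur residues on silica and hydrogenated (H2, Pd/C, EtOAc) to 9.

Step 2. The aluminium hemiacetal may over-reduce to pentadecane-1,15-diol or release the aldehyde too slowly for clean trapping. The fallback sets out from 1 and returns at 7, fixing the aldehyde oxidation level through a chelated amide and an isolated aldehyde. Lactone 1 is opened with MeNH(OMe)·HCl/Me3Al in CH2Cl2 to give 15-hydroxy-N-methoxy-N-methylpentadecanamide F4. DIBAL-H (2.2 equiv, THF, −78 °C) then gives, after work-up, 15-hydroxypentadecanal F5, which is added to ylide 4 (THF, −78 °C → rt) to give 7 after acidification.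

Step 1. The melt may give incomplete O-alkyl cleavage or dark, hard-to-purify material. The fallback sets out from 1 and returns at 4, using silyl-iodide dealkylation and a separate quaternisation. Lactone 1 is cleaved with Me3SiI made in situ (TMSCl/NaI, MeCN, 80 °C) to give trimethylsilyl 15-iodopentadecanoate F1, which is hydrolysed on aqueous work-up to 15-iodopentadecanoic acid F2. PPh3 in refluxing MeCN converts F2 into (14-carboxytetradecyl)triphenylphosphonium iodide F3, and two equivalents of KHMDS in THF turn F3 into ylide 4.

## Further compounds

F1 | step 1 | trimethylsilyl 15-iodopentadecanoate | C[Si](C)(C)OC(=O)CCCCCCCCCCCCCCI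
F2 | step 1 | 15-iodopentadecanoic acid | OC(=O)CCCCCCCCCCCCCCI
F3 | step 1 | (14-carboxytetradecyl)triphenylphosphonium iodide | OC(=O)CCCCCCCCCCCCCC[P+](c1ccccc1)(c1ccccc1)c1ccccc1.[I-]
F4 | step 2 | 15-hydroxy-N-methoxy-N-methylpentadecanamide | CON(C)C(=O)CCCCCCCCCCCCCCO
F5 | step 2 | 15-hydroxypentadecanal | O=CCCCCCCCCCCCCCCO
F6 | step 3 | S-(pyridin-2-yl) (15Z)-30-hydroxytriacont-15-enethioate | O=C(Sc1ccccn1)CCCCCCCCCCCCC/C=C\CCCCCCCCCCCCCCO
F7 | step 3 | (16Z)-oxacyclohentriacont-16-en-2-one | O=C1CCCCCCCCCCCCC/C=C\CCCCCCCCCCCCCCO1
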